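**Remarks on the chemistry (assumptions).** (a) Compound 30 is carried as the mixture of C3 epimers; C3 loses its sulfonyl group in step 19. (b) The closure in step 18 is classed as endo with respect to the oxirane, because both C1 and C2 become ring atoms; this is the one point corrected. The descriptors were checked and need no change: target (1R,6R,8S,4Z); the oxirane carbon C1 of 28 is S only because the CIP ranking changes. (c) The (S)-oxazaborolidine in step 8 and the (S,S) boron controller in step 12 are assigned from the usual models; if either sense were the reverse on these substrates, the antipode is used in the same step. Germacrane numbering is used throughout.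

## Structural features

The target is a ten-membered carbocycle (C1–C10) fused along C6–C7 to a butenolide (C7=C11, C12 carbonyl, ring oxygen on C6). C7=C11 is therefore a tetrasubstituted alkene carrying four oxygenated carbons: C6 and C8 on C7, C12 and C13 on C11. The ring also holds the (4Z)-trisubstituted alkene C4=C5 with its methyl group C15 and the exocyclic methylene C10=C14. There are three stereocentres: C1 (R, free hydroxyl), C6 (R, lactone oxygen) and C8 (S, acetate). C6 and C8 flank the sp2 carbon C7 in a 1,3-syn relation, and C1 is insulated from both by C9 and C10, so each must be set on its own. The fragile points are the butenolide (C6–H is gamma to the carbonyl and allylic to C4=C5, so base enolises or epimerises it), the two allylic acetates, the doubly allylic C6–O bond (acid-labile), and translactonisation towards O8 whenever O8 is free. The real difficulties are the medium ring with three sp2 units, the geometry of the C7=C11 unit (C12 cis to C6, C13 cis to C8) and the ordering of five oxygen functions. The key step uses the fact that C3 is allylic to the Z C4=C5 alkene and 1,3 to the C1 carbinol: a sulfonyl-stabilised C3 carbanion opens a C1–C2 oxirane at C2, which forms C2–C3, closes the ten-membered ring and frees the C1 hydroxyl with its configuration already in place, while the butenolide is masked as the 6,12-acetonide (a 4,7-dihydro-1,3-dioxepine on C7=C11).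

## Logic of the disconnections

38 to 35: the lactone acyl–oxygen bond C12–O6 is cut, C12 is taken back to the alcohol level, and O1 is given a silyl group (37). A butenolide with an acidic C6–H cannot pass through carbanion chemistry, and as a Z-ene-1,4-diol (35) it is harmless. The demand is an oxidation that takes the primary allylic C12–OH before the secondary C6–OH and spares the acetates, and a final desilylation that is not basic.

35 to 30: no skeletal bond is cut. The acetate O–acyl bonds, the ketal C–O bonds, the O1–Si bond and the C3–H bond are exchanged for PMB ethers, the acetonide, a free C1–OH and C3–SO2Ph (34, 33, 32, 31, 30). Compound 30 then carries only base-stable groups plus the auxiliary that made C3 nucleophilic. The demand is orthogonal removal in the order sulfone, PMB, acetonide, silyl, and a desulfonylation that does not move or isomerise C4=C5.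

30 to 28 (key): the C2–C3 bond is cut. C3 is allylic and 1,3 to the C1 carbinol, so the retron is a sulfonyl carbanion plus a C1–C2 oxirane. The gain is the opening of the ring to an acyclic chain in which C1 is already fixed. The demand is attack at C2 (not C1, not C14), alpha alkylation of the allyl anion, retention of the Z alkene, and cyclisation over oligomerisation.

28 to 21: the C3–S bond is cut (sulfinate displacement on 26), then the C2–O oxirane bond and the C1–C10 bond (25, 23). C1 and C2 come from a chloroacetyl unit added to the C10 vinyllithium, and C1 is set by reduction of the chloroketone. The gain is that the whole southern terminus reduces to a vinylic bromide (21). The demand is reagent-controlled ketone reduction, and introduction of the acidic sulfone only after the last strongly basic step.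

21 to 16 and 18: the C8–C9 bond is cut. C8 is an aldehyde masked as a lactol with O13 (16), and C9/C10/C14 are a 2-bromoallyl unit (18). Allylboration sets C8 and frees O13, so both oxygens take the same PMB group in one operation (20, 21). The demand is reagent control at C8 and reaction through the open form of the lactol without dehydration to a furan.

16 to 10 and 4: the C6–C7 bond is cut (11), C6 is set by reduction of ketone 12 to 13, and O6/O12 are tied as the acetonide (15). The gain is two small fragments, a bromobutenolide and a Z-enal. The demand is a vinyl-metal coupling that tolerates a lactone, and facial control at a ketone flanked by two sp2 carbons.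

10 to 5: the C7=C11 bond and the C8 acyl–O13 bond are cut (8, 7). The symmetric ketone 5 has no alkene geometry to control: the arm that lactonises becomes C13, the other C12. The demand is only alpha-bromination of the butenolide.

4 to 1 and 18 to 17: the amide and silyl bonds of 3 are cut back to butenolide 1, whose ring fixes the Z geometry of C4=C5; the C–Sn bond of 18 is cut back to 17.

## Other disconnections considered

Alternative 1: The cut is C6–C7. The seco compound A2, with a Z-allylic chloride at C6 and a tributylstannyl group on C7, would be closed with Pd2(dba)3, AsPh3 and CuI to the triene ester A1.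
- In its favour: the coupling is neutral, so an ester and silyl ethers are tolerated; C12 is already at the acid oxidation level; no auxiliary has to be removed afterwards.
- Against it here: A1 has a CH2 group at C6. The lactone oxygen and the C6 stereocentre would have to be installed afterwards by oxidising a doubly allylic position of a strained triene, with regio- and facial control. The allyl–palladium intermediate can also lose the Z geometry of C4=C5 or couple at C4, and a stannane on a fully substituted alkene transmetalates slowly.
- Comparison: on mechanism and functional-group tolerance it is the equal or the better of the chosen plan, and it is the better on oxidation-state economy at C12. On structure the chosen plan is better, because C6–O is present and stereodefined before the ring is closed. On step economy the two are about equal up to the ring; Alternative 1 is worse after it.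

Alternative 2: The cut is the temporary C6–C10 bond of a hydroazulene. The C6 alkoxide of the bicyclic tosylate A4 would expel the C14 sulfonate in a Grob fragmentation, merging the five- and seven-membered rings into the cyclodecadienone A3 with the C6 ketone and C10=C14.
- In its favour: the ten-membered ring arises from a bicycle without an entropic penalty or high dilution; fragmentations of this kind are stereoelectronically well defined; C1 and C8 are carried through unchanged.
- Against it here: A3 lacks C11, C12 and C13 entirely. The butenolide would have to be built at C7 of a ketone whose C8 silyloxy group is beta to the enolisable position (risk of elimination). The Z enone is prone to isomerisation and transannular reactions, the C6 ketone must then be reduced with facial control in a flexible ring, and A4 with its quaternary C10 is itself a long synthesis.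
- Comparison: on the ring-forming mechanism it is the better of the two. On C1 and C8 it is equal. On structure and step economy it is worse, because three carbons and the C6 stereocentre remain to be added after the ring exists.

Alternative 3: The cut is C8–C9, made by ring contraction. n-BuLi would exchange tin for lithium at C8 of the eleven-membered allyl ether A6, and the Still–Wittig [2,3]-shift would form C8–C9, break O–C14 and create C10=C14, giving the carbinol A5.
- In its favour: one step closes the carbocycle, sets C8 and makes the exocyclic methylene; the large ring is first closed through an easier C–O bond; the butenolide mask is the same acetonide; there is no auxiliary to remove.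
- Against it here: the lithiated C8 is allylic to C7=C11, so the carbanion is delocalised and configurationally labile. The C8 configuration would then depend on ring conformation and not on the stannane. A [1,2]-shift or reaction through C11 can compete, and an enantioenriched alpha-alkoxystannane next to a tetrasubstituted alkene is hard to make.
- Comparison: on the masking strategy it is equal. On bond economy in the key step it is the better. On predictability of the mechanism and on the length of the route to A6 it is worse than the chosen plan, where C8 and C1 are set by separate reagent-controlled steps.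

Key step: step 18

## Steps

Step 1
Reactants: 1 4-methylfuran-2(5H)-one
Product: 3 (Z)-4-(tert-butyldiphenylsilyloxy)-N-methoxy-N,3-dimethylbut-2-enamide, via hydroxy Weinreb amide 2 (not isolated)
Conditions: MeNH(OMe)·HCl, AlMe3, CH2Cl2, 0 °C; aqueous tartrate work-up; then TBDPSCl, imidazole, DMF, 0 °C
Reagents that add atoms: N,O-dimethylhydroxylamine hydrochloride (CNOC.Cl); tert-butyl(chloro)diphenylsilane (CC(C)(C)[Si](Cl)(c1ccccc1)c1ccccc1)
Why: Aminolysis of the lactone by the aluminium amide (Weinreb amide formation) opens the ring without touching the alkene, so the Z geometry is that of the butenolide; silylating the primary alcohol at once prevents relactonisation.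

Step 2
Reactants: 3 (Z)-silyloxy Weinreb amide
Product: 4 (Z)-4-(tert-butyldiphenylsilyloxy)-3-methylbut-2-enal (C3–C6 fragment, aldehyde carbon = C6)
Conditions: i-Bu2AlH, THF, −78 °C; aqueous tartrate work-up
Reagents that add atoms: none
Why: Reduction of a Weinreb amide with i-Bu2AlH stops at the aldehyde because the chelated tetrahedral adduct collapses only on work-up; a beta,beta-disubstituted Z-enal should keep its geometry under neutral, cold handling.

Step 3
Reactants: 5 1,3-dihydroxyacetone (used as its commercial dimer)
Product: 7 4-(hydroxymethyl)furan-2(5H)-one, via ethyl 4-hydroxy-3-(hydroxymethyl)but-2-enoate 6 (not isolated)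
Conditions: Ph3P=CHCO2Et, CH2Cl2, rt
Reagents that add atoms: ethyl (triphenylphosphoranylidene)acetate (CCOC(=O)C=P(c1ccccc1)(c1ccccc1)c1ccccc1)
Why: Wittig olefination of the activated ketone with a stabilised ylide, then spontaneous lactonisation; the ketone is symmetric, so there is no alkene isomer problem, and the arm that lactonises is thereby C13 (cis to the C8 carbonyl) and the free arm C12.

Step 4
Reactants: 7 4-(hydroxymethyl)furan-2(5H)-one
Product: 8 4-[(tert-butyldimethylsilyloxy)methyl]furan-2(5H)-one
Conditions: TBSCl, imidazole, DMF, 0 °C to rt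
Reagents that add atoms: tert-butyl(chloro)dimethylsilane (CC(C)(C)[Si](C)(C)Cl)
Why: Standard silylation of a primary alcohol; O12 must be masked because the C6 ketone of 12 would otherwise be trapped as a hemiketal and dehydrate to a furan.

Step 5
Reactants: 8 silyloxymethyl butenolide
Product: 10 3-bromo-4-[(tert-butyldimethylsilyloxy)methyl]furan-2(5H)-one, via trans-dibromolactone 9 (not isolated)
Conditions: Br2, CH2Cl2, 0 °C; then Et3N, 0 °C to rt
Reagents that add atoms: bromine (BrBr)
Why: Bromination–dehydrobromination: bromine adds across the enoate alkene and Et3N removes the acidic alpha proton with loss of the beta bromide, which leaves bromine on C7, the alpha carbon.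

Step 6
Reactants: 10 bromobutenolide; 4 Z-enal
Product: 11 3-[(2Z)-4-(tert-butyldiphenylsilyloxy)-1-hydroxy-3-methylbut-2-en-1-yl]-4-[(tert-butyldimethylsilyloxy)methyl]furan-2(5H)-one (both C6 epimers)
Conditions: CrCl2 (4 equiv), NiCl2 (2 mol %), DMF, rt
Reagents that add atoms: none
Why: Nozaki–Hiyama–Kishi coupling: nickel inserts into the alkenyl C–Br bond, and the alkenylchromium species formed by transmetalation adds 1,2 to the enal while tolerating the lactone and both silyl ethers; C6 is formed without control and is corrected in steps 7 and 8.

Step 7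
Reactants: 11 C6 carbinol (epimer mixture)
Product: 12 3-[(2Z)-4-(tert-butyldiphenylsilyloxy)-3-methylbut-2-enoyl]-4-[(tert-butyldimethylsilyloxy)methyl]furan-2(5H)-one
Conditions: Dess–Martin periodinane, NaHCO3, CH2Cl2, 0 °C
Reagents that add atoms: none
Why: Dess–Martin oxidation of the secondary, doubly allylic alcohol under buffered conditions, chosen because it is neutral enough to spare the Z enone and the silyl ethers.

Step 8
Reactants: 12 C6 ketone
Product: 13 (6R)-carbinol, 3-[(1R,2Z)-4-(tert-butyldiphenylsilyloxy)-1-hydroxy-3-methylbut-2-en-1-yl]-4-[(tert-butyldimethylsilyloxy)methyl]furan-2(5H)-one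
Conditions: (S)-1-methyl-3,3-diphenyltetrahydro-1H,3H-pyrrolo[1,2-c][1,3,2]oxazaborole (0.3 equiv), catecholborane, toluene, −78 °C
Reagents that add atoms: none
Why: Corey–Bakshi–Shibata reduction: the ketone should bind the catalyst boron on the side of the smaller Z-alkenyl group, with the fully substituted butenolide carbon C7 as the large group, so the (S)-catalyst delivers hydride to give the (6R) alcohol; catecholborane at −78 °C avoids conjugate reduction and hydroboration.

Step 9
Reactants: 13 (6R)-carbinol
Product: 15 acetonide lactone, the 6,12-O-isopropylidene derivative of 14 (2,2-dimethyl-4,7-dihydro-1,3-dioxepine fused at C7=C11 to the 8,13-butenolide; 6R; C3 OTBDPS), via desilylated diol 14 (not isolated)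
Conditions: camphorsulfonic acid (0.1 equiv), MeOH–CH2Cl2, 0 °C; evaporate; then 2,2-dimethoxypropane, CH2Cl2, 0 °C; Et3N quench
Reagents that add atoms: 2,2-dimethoxypropane (COC(C)(C)OC)
Why: Acid-catalysed methanolysis removes the primary TBS ether much faster than the TBDPS ether, and transketalisation then ties O6 and O12, the only hydroxyl pair held cis on C7=C11, into the seven-membered acetonide; C6 is not touched.

Step 10
Reactants: 15 acetonide lactone
Product: 16 lactol (C8 hemiacetal of 15, both anomers; the masked C8 aldehyde with O13)
Conditions: i-Bu2AlH (1.2 equiv), CH2Cl2, −78 °C; aqueous tartrate work-up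
Reagents that add atoms: none
Why: Partial reduction of a lactone to the lactol with about one equivalent of i-Bu2AlH at −78 °C; the lactol is kept away from acid because it would dehydrate to a furan.

Step 11
Reactants: 17 2,3-dibromopropene
Product: 18 (2-bromoallyl)tributylstannane
Conditions: Bu3SnLi (from Bu3SnH and LDA), THF, −78 °C
Reagents that add atoms: tributyltin hydride, used as its lithium derivative (CCCC[SnH](CCCC)CCCC)
Why: Substitution of the allylic bromide by the stannyl anion (SN2 or SN2′, which give the same product here); the vinylic bromide is far less reactive at −78 °C.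

Step 12
Reactants: 16 lactol; 18 (2-bromoallyl)tributylstannane
Product: 20 (6R,8S)-diol, the C8 2-bromoallyl carbinol with free C13 hydroxymethyl on the 6,12-acetonide (C3 OTBDPS), via B-(2-bromoallyl)diazaborolidine 19 (not isolated)
Conditions: (4S,5S)-2-bromo-4,5-diphenyl-1,3-ditosyl-1,3,2-diazaborolidine (from the (S,S)-bis-sulfonamide and BBr3, volatiles removed), 18, CH2Cl2, rt; then 16, −78 °C; pH 7 buffer
Reagents that add atoms: none
Why: Allylboration through a six-membered chair transition state: tin-to-boron exchange gives the chiral allylborane 19, which adds to the open hydroxy-enal form of the lactol; the (S,S) controller is chosen to deliver the allyl group to the Si face of the C8 aldehyde, which gives (8S) by reagent control, and an excess of 19 covers the free hydroxyl.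

Step 13
Reactants: 20 (6R,8S)-diol
Product: 21 bis-PMB ether (C8 and C13 OPMB, C10 vinylic bromide, 6,12-acetonide, C3 OTBDPS)
Conditions: NaH, 4-methoxybenzyl chloride, n-Bu4NI (cat.), THF–DMF, 0 °C to rt
Reagents that add atoms: 4-methoxybenzyl chloride (COc1ccc(CCl)cc1)
Why: Double Williamson etherification; the secondary C8 and primary C13 alkoxides are both benzylated, and the vinylic bromide and the acetonide are inert to NaH at this temperature.

Step 14
Reactants: 21 vinylic bromide
Product: 23 chloromethyl ketone (C10–C1(=O)–C2H2Cl enone), via C10 vinyllithium 22 (not isolated)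
Conditions: t-BuLi (2.1 equiv), Et2O, −78 °C; then ClCH2C(O)N(OMe)Me, −78 °C; H2O
Reagents that add atoms: 2-chloro-N-methoxy-N-methylacetamide (CON(C)C(=O)CCl)
Why: Bromine–lithium exchange with two equivalents of t-BuLi gives vinyllithium 22, and its acylation by the Weinreb amide stops at the ketone because the tetrahedral adduct is stable at −78 °C; this forms the C10–C1 bond.

Step 15
Reactants: 23 chloromethyl ketone
Product: 25 (1S)-oxirane (C1–C2 epoxide on C10; C8 and C13 OPMB, 6,12-acetonide, C3 OTBDPS), via (1S)-chlorohydrin 24 (not isolated)
Conditions: (S)-oxazaborolidine as in step 8 (0.3 equiv), catecholborane, toluene, −78 °C; MeOH; then K2CO3, MeOH, 0 °C to rt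
Reagents that add atoms: none
Why: Corey–Bakshi–Shibata reduction with the alkenyl group as the large and CH2Cl as the small substituent should give the (1S)-chlorohydrin with the (S)-catalyst; carbonate then closes the oxirane by intramolecular Williamson displacement at C2, which leaves the C1–O bond and the C1 configuration untouched.

Step 16
Reactants: 25 epoxide silyl ether
Product: 26 C3 allylic alcohol
Conditions: n-Bu4NF, THF, 0 °C
Reagents that add atoms: none
Why: Fluoride cleaves the only silyl ether present; the oxirane, the PMB ethers and the acetonide are stable to n-Bu4NF at 0 °C.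

Step 17
Reactants: 26 C3 allylic alcohol
Product: 28 seco C3 allylic phenyl sulfone with the C1–C2 oxirane (precursor of the key step), via allylic mesylate 27 (not isolated)
Conditions: MsCl, Et3N, THF, −40 °C; then PhSO2Na, n-Bu4NI (cat.), DMF, −40 °C to rt
Reagents that add atoms: sodium benzenesulfinate ([Na+].[O-]S(=O)c1ccccc1)
Why: Mesylation of the primary allylic alcohol and SN2 displacement by the sulfur atom of the sulfinate (S-alkylation) give the allylic sulfone; attack is at the primary carbon C3, so the Z alkene is not moved, and the sulfinate is too weak a nucleophile to open the oxirane.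

Step 18
Reactants: 28 seco epoxy sulfone
Product: 30 ten-membered C1 alcohol bearing the C3 phenylsulfonyl group (C3 epimers, one drawn), via lithiated sulfone 29 (not isolated)
Conditions: LDA (1.1 equiv), THF, 2 mM, −78 °C, then slowly to 0 °C; H2O
Reagents that add atoms: none
Why: LDA removes a proton from C3, which is both allylic and alpha to the sulfonyl group, and the lithiated allyl sulfone 29 attacks the unsubstituted oxirane carbon C2 in an SN2 fashion, forming C2–C3 and releasing the C1 alkoxide. The closest known reaction type is the intramolecular alkylation of sulfone-stabilised allylic carbanions by epoxides or allylic halides, used to close ten- and fourteen-membered terpenoid rings. The one ring formed is the ten-membered carbocycle; both oxirane carbons become ring members, so the closure is of the endo type (10-endo-tet in the exo/endo convention for epoxides), the nine-membered exo alternative being attack at the more hindered C1. No stereocentre of the target is created: C1 keeps the configuration set in step 15 because only the C2–O bond breaks, and the new C3 centre is a mixture that is erased in step 19. The step needs C2 attack over C1 and over SN2′ attack at C14, which a lithium counter-ion without Lewis acid or copper favours; alpha over gamma alkylation, normal for sulfonyl carbanions whose charge sits next to sulfur; and cyclisation over oligomerisation, served by high dilution and by the Z C4=C5 alkene and the cis-fused dioxepine, which turn the two chain ends towards each other. The Z geometry of C4=C5 should survive because alpha-sulfonyl allyl anions alkylate without loss of alkene configuration. The lactone and both acetates are absent at this stage, and an amide base is used so that no external nucleophile competes for the oxirane.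

Step 19
Reactants: 30 cyclised hydroxy sulfone
Product: 31 ten-membered C1 alcohol with C3 as CH2 (C8 and C13 OPMB, 6,12-acetonide)
Conditions: [1,3-bis(diphenylphosphino)propane]PdCl2 (5 mol %), LiBHEt3, THF, 0 °C
Reagents that add atoms: none
Why: Palladium-catalysed reductive desulfonylation: zerovalent palladium, formed from the divalent precatalyst and hydride, ionises the allylic C3–S bond and hydride returns to the same terminus of the allyl complex, a reaction type known to keep the position and geometry of the alkene with this bidentate phosphine; the epimer mixture converges on one compound.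

Step 20
Reactants: 31 C1 alcohol
Product: 32 C1 tert-butyldimethylsilyl ether
Conditions: TBSOTf, 2,6-lutidine, CH2Cl2, −78 to 0 °C
Reagents that add atoms: tert-butyldimethylsilyl trifluoromethanesulfonate (CC(C)(C)[Si](C)(C)OS(=O)(=O)C(F)(F)F)
Why: Silylation of the secondary allylic alcohol with the silyl triflate and a hindered base; the group must outlast steps 21 to 24 so that only O8 and O13 are acetylated and O1 is not oxidised.

Step 21
Reactants: 32 bis-PMB ether
Product: 33 C8,C13-diol (C1 OTBS, 6,12-acetonide)
Conditions: DDQ (2.5 equiv), CH2Cl2–pH 7 buffer (10:1), 0 °C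
Reagents that add atoms: none
Why: Oxidative cleavage of both 4-methoxybenzyl ethers by DDQ through benzylic hydride abstraction and hydrolysis of the oxocarbenium ions; buffer and low temperature spare the acetonide and the doubly allylic C6–H.

Step 22
Reactants: 33 C8,C13-diol
Product: 34 C8,C13-diacetate (C1 OTBS, 6,12-acetonide)
Conditions: Ac2O, pyridine, 4-(dimethylamino)pyridine (cat.), CH2Cl2, 0 °C to rt
Reagents that add atoms: acetic anhydride (CC(=O)OC(C)=O)
Why: Acylation of the primary C13 and secondary C8 alcohols under nucleophilic catalysis; fixing O8 as the acetate before C12 is oxidised rules out lactonisation towards O8.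

Step 23
Reactants: 34 acetonide diacetate
Product: 35 C6,C12-diol (C8 and C13 OAc, C1 OTBS)
Conditions: pyridinium p-toluenesulfonate (0.2 equiv), MeOH, 0 °C to rt
Reagents that add atoms: none
Why: Acid-catalysed transketalisation in methanol: the seven-membered acetonide opens at the ketal carbon much faster than the doubly allylic C6–O bond can ionise, and the secondary TBS ether and the acetates should survive the short, cold exposure.

Step 24
Reactants: 35 C6,C12-diol
Product: 37 C1-silylated 6,12-olide, via lactol 36 (not isolated)
Conditions: 2,2,6,6-tetramethylpiperidine-1-oxyl (0.2 equiv), PhI(OAc)2 (2.5 equiv), CH2Cl2, rt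
Reagents that add atoms: none
Why: Oxoammonium oxidation takes the less hindered primary allylic C12 alcohol to the aldehyde, which is caught by the cis C6 hydroxyl as lactol 36 and oxidised once more to the butenolide (oxidative lactonisation of a 1,4-diol); C6 keeps its configuration because its C–O bond is never broken.

Step 25
Reactants: 37 C1-silylated lactone
Product: 38 8alpha,13-diacetoxy-1beta-hydroxygermacra-4,7(11),10(14)-trien-6alpha,12-olide
Conditions: HF·pyridine, pyridine, THF, 0 °C to rt
Reagents that add atoms: none
Why: Fluoride-induced desilylation under buffered, slightly acidic conditions, chosen because basic fluoride would enolise the butenolide or attack the allylic acetates.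

## Compound list

1 | 4-methylfuran-2(5H)-one | CC1=CC(=O)OC1 | starting material
2 | (Z)-4-hydroxy-N-methoxy-N,3-dimethylbut-2-enamide | CON(C)C(=O)/C=C(/C)CO | intermediate (not isolated)
3 | (Z)-4-(tert-butyldiphenylsilyloxy)-N-methoxy-N,3-dimethylbut-2-enamide | CON(C)C(=O)/C=C(/C)CO[Si](c1ccccc1)(c1ccccc1)C(C)(C)C | intermediate
4 | (Z)-4-(tert-butyldiphenylsilyloxy)-3-methylbut-2-enal | O=C/C=C(/C)CO[Si](c1ccccc1)(c1ccccc1)C(C)(C)C | intermediate
5 | 1,3-dihydroxyacetone | OCC(=O)CO | starting material
6 | ethyl 4-hydroxy-3-(hydroxymethyl)but-2-enoate | CCOC(=O)C=C(CO)CO | intermediate (not isolated)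
7 | 4-(hydroxymethyl)furan-2(5H)-one | O=C1OCC(CO)=C1 | intermediate
8 | 4-[(tert-butyldimethylsilyloxy)methyl]furan-2(5H)-one | O=C1OCC(CO[Si](C)(C)C(C)(C)C)=C1 | intermediate
9 | 3,4-dibromo-4-[(tert-butyldimethylsilyloxy)methyl]dihydrofuran-2(3H)-one (racemic trans-dibromide) | O=C1OCC(Br)(CO[Si](C)(C)C(C)(C)C)C1Br | intermediate (not isolated)
10 | 3-bromo-4-[(tert-butyldimethylsilyloxy)methyl]furan-2(5H)-one | O=C1OCC(CO[Si](C)(C)C(C)(C)C)=C1Br | intermediate
11 | 3-[(2Z)-4-(tert-butyldiphenylsilyloxy)-1-hydroxy-3-methylbut-2-en-1-yl]-4-[(tert-butyldimethylsilyloxy)methyl]furan-2(5H)-one (both C6 epimers) | O=C1OCC(CO[Si](C)(C)C(C)(C)C)=C1C(O)/C=C(/C)CO[Si](c1ccccc1)(c1ccccc1)C(C)(C)C | intermediate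
12 | 3-[(2Z)-4-(tert-butyldiphenylsilyloxy)-3-methylbut-2-enoyl]-4-[(tert-butyldimethylsilyloxy)methyl]furan-2(5H)-one | O=C1OCC(CO[Si](C)(C)C(C)(C)C)=C1C(=O)/C=C(/C)CO[Si](c1ccccc1)(c1ccccc1)C(C)(C)C | intermediate
13 | 3-[(1R,2Z)-4-(tert-butyldiphenylsilyloxy)-1-hydroxy-3-methylbut-2-en-1-yl]-4-[(tert-butyldimethylsilyloxy)methyl]furan-2(5H)-one | O=C1OCC(CO[Si](C)(C)C(C)(C)C)=C1[C@H](O)/C=C(/C)CO[Si](c1ccccc1)(c1ccccc1)C(C)(C)C | intermediate
14 | 3-[(1R,2Z)-4-(tert-butyldiphenylsilyloxy)-1-hydroxy-3-methylbut-2-en-1-yl]-4-(hydroxymethyl)furan-2(5H)-one | O=C1OCC(CO)=C1[C@H](O)/C=C(/C)CO[Si](c1ccccc1)(c1ccccc1)C(C)(C)C | intermediate (not isolated)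
15 | acetonide lactone: 6,12-O-isopropylidene derivative of 14, dioxepine fused at C7=C11 to the 8,13-butenolide, (6R) | O=C1OCC2=C1[C@@H](/C=C(/C)CO[Si](c3ccccc3)(c3ccccc3)C(C)(C)C)OC(C)(C)OC2 | intermediate
16 | lactol: C8 hemiacetal of 15 (both anomers) | OC1OCC2=C1[C@@H](/C=C(/C)CO[Si](c3ccccc3)(c3ccccc3)C(C)(C)C)OC(C)(C)OC2 | intermediate
17 | 2,3-dibromopropene | C=C(Br)CBr | starting material
18 | (2-bromoallyl)tributylstannane | C=C(Br)C[Sn](CCCC)(CCCC)CCCC | intermediate
19 | (4S,5S)-2-(2-bromoallyl)-4,5-diphenyl-1,3-bis(4-methylphenylsulfonyl)-1,3,2-diazaborolidine | C=C(Br)CB1N(S(=O)(=O)c2ccc(C)cc2)[C@@H](c2ccccc2)[C@H](c2ccccc2)N1S(=O)(=O)c1ccc(C)cc1 | intermediate (not isolated)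
20 | (6R,8S)-diol: C8 2-bromoallyl carbinol, C13 hydroxymethyl, 6,12-acetonide, C3 OTBDPS | C=C(Br)C[C@H](O)C2=C(CO)COC(C)(C)O[C@@H]2/C=C(/C)CO[Si](c1ccccc1)(c1ccccc1)C(C)(C)C | intermediate
21 | bis-PMB ether of 20 | C=C(Br)C[C@H](OCc1ccc(OC)cc1)C2=C(COCc1ccc(OC)cc1)COC(C)(C)O[C@@H]2/C=C(/C)CO[Si](c1ccccc1)(c1ccccc1)C(C)(C)C | intermediate
22 | C10 vinyllithium from 21 | C=C([Li])C[C@H](OCc1ccc(OC)cc1)C2=C(COCc1ccc(OC)cc1)COC(C)(C)O[C@@H]2/C=C(/C)CO[Si](c1ccccc1)(c1ccccc1)C(C)(C)C | intermediate (not isolated)
23 | chloromethyl ketone (C1 ketone, C2 chloride) | C=C(C(=O)CCl)C[C@H](OCc1ccc(OC)cc1)C2=C(COCc1ccc(OC)cc1)COC(C)(C)O[C@@H]2/C=C(/C)CO[Si](c1ccccc1)(c1ccccc1)C(C)(C)C | intermediate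
24 | (1S)-chlorohydrin | C=C([C@H](O)CCl)C[C@H](OCc1ccc(OC)cc1)C2=C(COCc1ccc(OC)cc1)COC(C)(C)O[C@@H]2/C=C(/C)CO[Si](c1ccccc1)(c1ccccc1)C(C)(C)C | intermediate (not isolated)
25 | (1S)-C1–C2 oxirane, C3 OTBDPS | C=C([C@H]1CO1)C[C@H](OCc3ccc(OC)cc3)C2=C(COCc3ccc(OC)cc3)COC(C)(C)O[C@@H]2/C=C(/C)CO[Si](c3ccccc3)(c3ccccc3)C(C)(C)C | intermediate
26 | C3 allylic alcohol with C1–C2 oxirane | C=C([C@H]1CO1)C[C@H](OCc3ccc(OC)cc3)C2=C(COCc3ccc(OC)cc3)COC(C)(C)O[C@@H]2/C=C(/C)CO | intermediate
27 | C3 allylic mesylate | C=C([C@H]1CO1)C[C@H](OCc3ccc(OC)cc3)C2=C(COCc3ccc(OC)cc3)COC(C)(C)O[C@@H]2/C=C(/C)COS(C)(=O)=O | intermediate (not isolated)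
28 | seco C3 allylic phenyl sulfone with C1–C2 oxirane (C8 and C13 OPMB, 6,12-acetonide) | C=C([C@H]1CO1)C[C@H](OCc3ccc(OC)cc3)C2=C(COCc3ccc(OC)cc3)COC(C)(C)O[C@@H]2/C=C(/C)CS(=O)(=O)c3ccccc3 | intermediate
29 | C3-lithiated sulfone | C=C([C@H]1CO1)C[C@H](OCc3ccc(OC)cc3)C2=C(COCc3ccc(OC)cc3)COC(C)(C)O[C@@H]2/C=C(/C)C([Li])S(=O)(=O)c3ccccc3 | intermediate (not isolated)
30 | ten-membered C1 alcohol with C3 phenylsulfonyl group (C3 epimers, one drawn) | C=C1C[C@H](OCc3ccc(OC)cc3)C2=C(COCc3ccc(OC)cc3)COC(C)(C)O[C@@H]2/C=C(/C)[C@H](S(=O)(=O)c3ccccc3)C[C@H]1O | intermediate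
31 | ten-membered C1 alcohol, C3 = CH2 | C=C1C[C@H](OCc3ccc(OC)cc3)C2=C(COCc3ccc(OC)cc3)COC(C)(C)O[C@@H]2/C=C(/C)CC[C@H]1O | intermediate
32 | C1 TBS ether of 31 | C=C1C[C@H](OCc3ccc(OC)cc3)C2=C(COCc3ccc(OC)cc3)COC(C)(C)O[C@@H]2/C=C(/C)CC[C@H]1O[Si](C)(C)C(C)(C)C | intermediate
33 | C8,C13-diol, C1 OTBS, 6,12-acetonide | C=C1C[C@H](O)C2=C(CO)COC(C)(C)O[C@@H]2/C=C(/C)CC[C@H]1O[Si](C)(C)C(C)(C)C | intermediate
34 | C8,C13-diacetate, C1 OTBS, 6,12-acetonide | C=C1C[C@H](OC(C)=O)C2=C(COC(C)=O)COC(C)(C)O[C@@H]2/C=C(/C)CC[C@H]1O[Si](C)(C)C(C)(C)C | intermediate
35 | C6,C12-diol, C8 and C13 OAc, C1 OTBS | C=C1C[C@H](OC(C)=O)/C(=C(/CO)COC(C)=O)[C@H](O)/C=C(/C)CC[C@H]1O[Si](C)(C)C(C)(C)C | intermediate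
36 | C12 lactol (6,12-hemiacetal) | C=C1C[C@H](OC(C)=O)C2=C(COC(C)=O)C(O)O[C@@H]2/C=C(/C)CC[C@H]1O[Si](C)(C)C(C)(C)C | intermediate (not isolated)
37 | C1 TBS ether of the target lactone | C=C1C[C@H](OC(C)=O)C2=C(COC(C)=O)C(=O)O[C@@H]2/C=C(/C)CC[C@H]1O[Si](C)(C)C(C)(C)C | intermediate
38 | 8alpha,13-diacetoxy-1beta-hydroxygermacra-4,7(11),10(14)-trien-6alpha,12-olide | C=C1C[C@H](OC(C)=O)C2=C(COC(C)=O)C(=O)O[C@@H]2/C=C(/C)CC[C@H]1O | target

## Step count and least certain steps

Total step count: 25. Longest linear sequence: 22 steps (5 to 38, steps 3–10 and 12–25). Seventeen steps lead to the precursor 28 and seven follow the key step.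

**Step 18 (key step).** The most likely failure is intermolecular alkylation or simple non-reaction: a terminal oxirane is a sluggish electrophile at temperatures where the anion is stable, and on warming, oligomerisation, SN2′ attack at C14 or attack at C1 can overtake the strained ten-membered closure. Fallback, from 28 back to 32: open the oxirane of 28 at C2 with LiI and AcOH in THF to the (1S)-iodohydrin F1; silylate O1 (TBSOTf, 2,6-lutidine) to the silyloxy iodide F2; close the same C2–C3 bond by intramolecular sulfone alkylation of the primary iodide (LiN(SiMe3)2, THF, high dilution, −78 to 0 °C) to the cyclic silyloxy sulfone F3. An iodide reacts at low temperature and has no SN2′ or C1 pathway. Desulfonylation of F3 under the conditions of step 19 gives 32.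

**Step 8 (C6 by reduction).** The risk is poor facial discrimination, because both ketone substituents are sp2 carbons and the lactone carbonyl may also bind boron. Fallback, from 10 and 4 directly to 13: a catalytic asymmetric Nozaki–Hiyama–Kishi coupling (CrCl2, NiCl2, chiral sulfonamide ligand) forms C6–C7 and the C6 stereocentre in one step and leaves out 11 and 12; no new compound is made (F0).

**Step 12 (allylboration of the lactol).** The risk is dehydration of the lactol to a furan under the Lewis-acidic boron reagent, or consumption of the reagent by the free hydroxyl before the open aldehyde reacts. Fallback, from 15 back to 21: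
- open the lactone with MeNH(OMe)·HCl and AlMe3 to the hydroxy Weinreb amide F4;
- protect O13 with 4-methoxybenzyl trichloroacetimidate and La(OTf)3 (cat.) to the PMB ether F5;
- reduce with i-Bu2AlH to the free enal F6;
- allylate with 19 at −78 °C to the C8 carbinol F7;
- etherify with NaH and 4-methoxybenzyl chloride to reach 21.

**Step 19 (desulfonylation).** The risk is allylic transposition or Z-to-E isomerisation through the allyl–palladium complex, giving the C3=C4 isomer or the E alkene. Fallback, from 30 to 31: single-electron cleavage of the C–S bond with sodium amalgam and Na2HPO4 in MeOH–THF at −20 °C, a different mechanism that does not pass through a metal-bound allyl unit; no new compound is made (F0).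

**Step 24 (oxidative lactonisation).** The risk is competing oxidation of the doubly allylic C6 carbinol before the lactol has formed, which would give a dienone. Fallback, from 35 to 37 in two separate operations: MnO2 in CH2Cl2 to the isolated lactol 36, then Ag2CO3 on Celite in hot toluene for the lactol-to-lactone oxidation; no new compound is made (F0).

## Further compounds

F1 | step 18 | (1S)-iodohydrin of 28 (C1 OH, C2 iodide) | C=C([C@H](O)CI)C[C@H](OCc3ccc(OC)cc3)C2=C(COCc3ccc(OC)cc3)COC(C)(C)O[C@@H]2/C=C(/C)CS(=O)(=O)c3ccccc3
F2 | step 18 | C1 TBS ether of F1 | C=C([C@H](O[Si](C)(C)C(C)(C)C)CI)C[C@H](OCc3ccc(OC)cc3)C2=C(COCc3ccc(OC)cc3)COC(C)(C)O[C@@H]2/C=C(/C)CS(=O)(=O)c3ccccc3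
F3 | step 18 | ten-membered C1 TBS ether with C3 phenylsulfonyl group (C3 epimers, one drawn) | C=C1C[C@H](OCc3ccc(OC)cc3)C2=C(COCc3ccc(OC)cc3)COC(C)(C)O[C@@H]2/C=C(/C)[C@H](S(=O)(=O)c3ccccc3)C[C@H]1O[Si](C)(C)C(C)(C)C
F0 | step 8 | none | none
F4 | step 12 | C8 Weinreb amide with free C13 hydroxymethyl, 6,12-acetonide | CON(C)C(=O)C2=C(CO)COC(C)(C)O[C@@H]2/C=C(/C)CO[Si](c1ccccc1)(c1ccccc1)C(C)(C)C
F5 | step 12 | C13 PMB ether of F4 | CON(C)C(=O)C2=C(COCc1ccc(OC)cc1)COC(C)(C)O[C@@H]2/C=C(/C)CO[Si](c1ccccc1)(c1ccccc1)C(C)(C)C
F6 | step 12 | C8 enal, C13 OPMB | O=CC2=C(COCc1ccc(OC)cc1)COC(C)(C)O[C@@H]2/C=C(/C)CO[Si](c1ccccc1)(c1ccccc1)C(C)(C)C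
F7 | step 12 | (8S)-2-bromoallyl carbinol, C13 OPMB | C=C(Br)C[C@H](O)C2=C(COCc1ccc(OC)cc1)COC(C)(C)O[C@@H]2/C=C(/C)CO[Si](c1ccccc1)(c1ccccc1)C(C)(C)C
F0 | step 19 | none | none
F0 | step 24 | none | none
A1 | alternative 1 | methyl (4Z)-1-(tert-butyldiphenylsilyloxy)-8,13-bis(triethylsilyloxy)germacra-4,7(11),10(14)-trien-12-oate | C=C1C[C@H](O[Si](CC)(CC)CC)/C(=C(/C(=O)OC)CO[Si](CC)(CC)CC)C/C=C(/C)CC[C@H]1O[Si](c2ccccc2)(c2ccccc2)C(C)(C)C
A2 | alternative 1 | seco ester with C6 Z-allylic chloride and C7 tributylstannyl group | C=C(C[C@H](O[Si](CC)(CC)CC)/C(=C(/C(=O)OC)CO[Si](CC)(CC)CC)[Sn](CCCC)(CCCC)CCCC)[C@@H](CC/C(C)=C\CCl)O[Si](c1ccccc1)(c1ccccc1)C(C)(C)C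
A3 | alternative 2 | (4Z)-8-(tert-butyldimethylsilyloxy)-1-(4-methoxybenzyloxy)germacra-4,10(14)-dien-6-one | C=C1C[C@H](O[Si](C)(C)C(C)(C)C)CC(=O)/C=C(/C)CC[C@H]1OCc2ccc(OC)cc2
A4 | alternative 2 | hydroazulenol tosylate: C6–C10 bonded bicyclo[5.3.0]dec-4-ene, C6 OH, C14 OTs, C8 OTBS, C1 OPMB (ring-fusion configuration as drawn, lost on fragmentation) | Cc1ccc(cc1)S(=O)(=O)OC[C@]12C[C@H](O[Si](C)(C)C(C)(C)C)C[C@@]1(O)C=C(C)CC[C@H]2OCc1ccc(OC)cc1
A5 | alternative 3 | ten-membered C8 carbinol with C10=C14, C1 OTIPS, C13 OPMB, 6,12-acetonide | C=C1C[C@H](O)C2=C(COCc3ccc(OC)cc3)COC(C)(C)O[C@@H]2/C=C(/C)CC[C@H]1O[Si](C(C)C)(C(C)C)C(C)C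
A6 | alternative 3 | eleven-membered C8–O–C14 allyl ether with C8 tributylstannyl group | C=C1CO[C@H]([Sn](CCCC)(CCCC)CCCC)C2=C(COCc3ccc(OC)cc3)COC(C)(C)O[C@@H]2/C=C(/C)CC[C@H]1O[Si](C(C)C)(C(C)C)C(C)C
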